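**Retrosynthetic overview** (chromane numbering O1, C2–C8a for arene A and pyran ring B; cyclobutane ring D = Cb, Cc, Cd, Ce; ring C = the indane five-membered ring; ring E = catechol)
1. Target ⇒ desilylation and chromanone → chromene ⇒ Cd–aryl bond (ring E) by nickel-mediated radical arylation of the Cd alcohol ⇒ tetracyclic diketone.
2. Diketone ⇒ arene C5–Cc bond, closing ring C, by intramolecular Pd α-arylation of a cyclobutanone with the chromanone 5-triflate.
3. Precursor ⇒ arene C6–CH2 bond by Negishi coupling of a cyclobutylmethylzinc (from cis-pinonic acid by Baeyer–Villiger oxidation and iododecarboxylation) with a 6-iodochromanone (from phloroglucinol).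
4. Feature: in ring D the CMe2 carbon Ce sits between Cb (CH carrying the CH2 link to C6) and Cd (CH carrying the catechol), which is the 2,2-dimethyl-1,3-disubstituted pattern of cis-pinonic acid; Cb is bought, and quaternary Ce leaves Cc as the only α-carbon of the Cd ketone.
5. Ring order: B (on bought arene A), D (bought), C (key step), then the 3,4-ene of ring B; ring E is bought.

Key step: step 11

Assumption: (1R,3R)-cis-pinonic acid is used enantiopure (it is the oxidative-cleavage product of (1S,5S)-α-pinene), since it is the only source of absolute configuration. The alkyl radical route from its redox-active ester is avoided in the main line because a free cyclobutylmethyl radical next to CMe2 can ring-open.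

**Step 1**
Reactants: 1 phloroglucinol; 2 3-methylbut-2-enoic acid
Product: 4 5,7-dihydroxy-2,2-dimethylchroman-4-one, via aryl enone 3 (not isolated)
Conditions: Eaton's reagent (P2O5 in MeSO3H), 70 °C
Reagents that add atoms: none
Why: Friedel–Crafts acylation of the C3-symmetric triphenol gives the aryl enone, whose ortho-hydroxyl closes ring B by oxa-Michael addition, so no regiochemical choice arises.

**Step 2**
Reactants: 4 5,7-dihydroxy-2,2-dimethylchroman-4-one
Product: 5 5-hydroxy-7-methoxy-2,2-dimethylchroman-4-one
Conditions: MeI (1.1 equiv), K2CO3, acetone, rt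
Reagents that add atoms: iodomethane, CI
Why: Williamson etherification should alkylate only the 7-hydroxyl, because the 5-hydroxyl is hydrogen-bonded to the C4 carbonyl and far less nucleophilic.

**Step 3**
Reactants: 5 5-hydroxy-7-methoxy-2,2-dimethylchroman-4-one
Product: 6 5-hydroxy-6-iodo-7-methoxy-2,2-dimethylchroman-4-one
Conditions: BnMe3N·ICl2 (1.05 equiv), CaCO3, CH2Cl2/MeOH, rt
Reagents that add atoms: benzyltrimethylammonium dichloroiodate, C[N+](C)(C)Cc1ccccc1.Cl[I-]Cl
Why: Electrophilic aromatic iodination under buffered, non-acidic conditions should be directed by the free chelated 5-hydroxyl to its ortho carbon C6 in preference to C8, and one equivalent of the mild I+ donor limits di-iodination.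

**Step 4**
Reactants: 6 5-hydroxy-6-iodo-7-methoxy-2,2-dimethylchroman-4-one
Product: 7 6-iodo-7-methoxy-2,2-dimethyl-4-oxochroman-5-yl acetate
Conditions: Ac2O, pyridine, DMAP (cat.), CH2Cl2, rt
Reagents that add atoms: acetic anhydride, CC(=O)OC(C)=O
Why: DMAP-catalysed acylation masks the acidic phenol, which would otherwise protonate the organozinc reagent, with a group that is later removed together with the cyclobutyl acetate.

**Step 5**
Reactants: 8 (1R,3R)-cis-pinonic acid
Product: 9 2-[(1R,3R)-3-acetoxy-2,2-dimethylcyclobutyl]acetic acid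
Conditions: mCPBA (2 equiv), CHCl3, 40 °C
Reagents that add atoms: mCPBA, OOC(=O)c1cccc(Cl)c1
Why: Baeyer–Villiger oxidation, in which the secondary cyclobutyl carbon migrates in preference to methyl and with retention; it is run before any electron-rich aryl ketone is present to compete.

**Step 6**
Reactants: 9 2-[(1R,3R)-3-acetoxy-2,2-dimethylcyclobutyl]acetic acid
Product: 11 (1R,3S)-3-(iodomethyl)-2,2-dimethylcyclobutyl acetate, via acyl hypoiodite 10 (not isolated)
Conditions: PhI(OAc)2, I2, cyclohexane, hν (W lamp), reflux
Reagents that add atoms: iodine, II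
Why: Suárez-type iododecarboxylation (a Hunsdiecker variant), in which iodine-atom transfer to the cyclobutylmethyl radical is close to diffusion-controlled and should outrun ring opening toward the CMe2 carbon; Cb is not touched.

**Step 7**
Reactants: 11 (1R,3S)-3-(iodomethyl)-2,2-dimethylcyclobutyl acetate; 7 6-iodo-7-methoxy-2,2-dimethyl-4-oxochroman-5-yl acetate
Product: 13 6-{[(1S,3R)-3-acetoxy-2,2-dimethylcyclobutyl]methyl}-7-methoxy-2,2-dimethyl-4-oxochroman-5-yl acetate, via cyclobutylmethylzinc iodide 12 (not isolated)
Conditions: Zn dust (BrCH2CH2Br/TMSCl-activated), LiCl, THF, 40 °C; then 7, Pd(OAc)2 (3 mol%), SPhos (6 mol%), THF, 25→50 °C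
Reagents that add atoms: none
Why: Zinc insertion and Pd/SPhos Negishi coupling join the primary alkyl group to the di-ortho-substituted aryl iodide through two-electron organometallic intermediates, which keeps the strained ring closed and tolerates the ketone and both acetates.

**Step 8**
Reactants: 13 6-{[(1S,3R)-3-acetoxy-2,2-dimethylcyclobutyl]methyl}-7-methoxy-2,2-dimethyl-4-oxochroman-5-yl acetate
Product: 14 5-hydroxy-6-{[(1S,3R)-3-hydroxy-2,2-dimethylcyclobutyl]methyl}-7-methoxy-2,2-dimethylchroman-4-one
Conditions: LiOH·H2O (4 equiv), THF/MeOH/H2O, rt; aq. NH4Cl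
Reagents that add atoms: none
Why: Saponification cleaves the aryl and the cyclobutyl acetate in one operation, and 2,2-dimethylchroman-4-ones are stable to aqueous hydroxide at room temperature.

**Step 9**
Reactants: 14 5-hydroxy-6-{[(1S,3R)-3-hydroxy-2,2-dimethylcyclobutyl]methyl}-7-methoxy-2,2-dimethylchroman-4-one
Product: 15 6-{[(1S,3R)-3-hydroxy-2,2-dimethylcyclobutyl]methyl}-7-methoxy-2,2-dimethyl-4-oxochroman-5-yl trifluoromethanesulfonate
Conditions: PhNTf2 (1.2 equiv), K2CO3, DMF, rt
Reagents that add atoms: N-phenylbis(trifluoromethanesulfonimide), FC(F)(F)S(=O)(=O)N(c1ccccc1)S(=O)(=O)C(F)(F)F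
Why: Chemoselective O-triflation, since carbonate ionises only the phenol and the mild triflyl donor then sulfonylates the phenoxide and leaves the secondary alcohol untouched.

**Step 10**
Reactants: 15 6-{[(1S,3R)-3-hydroxy-2,2-dimethylcyclobutyl]methyl}-7-methoxy-2,2-dimethyl-4-oxochroman-5-yl trifluoromethanesulfonate
Product: 16 6-{[(1S)-2,2-dimethyl-3-oxocyclobutyl]methyl}-7-methoxy-2,2-dimethyl-4-oxochroman-5-yl trifluoromethanesulfonate
Conditions: Dess–Martin periodinane (1.3 equiv), CH2Cl2, rt
Reagents that add atoms: none
Why: Dess–Martin oxidation gives the cyclobutanone under neutral conditions that spare the aryl triflate; the ketone is unveiled only now because a zinc–carbon bond on the CH2 next to a 3-oxocyclobutane could fragment to a zinc enolate.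

**Step 11 (key step)**
Reactants: 16 6-{[(1S)-2,2-dimethyl-3-oxocyclobutyl]methyl}-7-methoxy-2,2-dimethyl-4-oxochroman-5-yl trifluoromethanesulfonate
Product: 17 cis-fused tetracyclic diketone (ring C closed by the C5–Cc bond; Cb S, Cc S; H atoms at Cb and Cc on the same face; C=O at Cd and at C4)
Conditions: Pd(OAc)2 (10 mol%), XPhos (20 mol%), anhydrous K3PO4 (2.5 equiv), toluene, 90 °C
Reagents that add atoms: none
Why: Pd(0) adds oxidatively to the C5–OTf bond (activated by the ortho acyl group), phosphate deprotonates the cyclobutanone at Cc, the only enolisable carbon because Ce is quaternary, and the C-bound Pd enolate reductively eliminates to form C5–Cc. This is the intramolecular Pd-catalysed ketone α-arylation, known for tethered aryl halides and triflates including 3-substituted cyclobutanones. Ring C closes in a 5-(enolexo)-exo-trig mode through a six-membered palladacycle. The new stereocentre Cc is controlled by Cb: the one-carbon CH2 tether lets palladium reach only the enolate face syn to it, so the fusion is cis, a trans-fused benzo-bicyclo[3.2.0] system being out of reach. The step needs chemoselectivity for the cyclobutanone over the chromanone enolate, which could only close a four-membered ring, and a weak non-nucleophilic base so that neither the triflate nor the strained ketone is attacked.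

**Step 12**
Reactants: 17 cis-fused tetracyclic diketone
Product: 18 Cd cyclobutanol of 17 (mainly the endo alcohol with OH cis to the C5–Cc bond expected; either epimer serves; chromanone intact)
Conditions: NaBH4 (0.5 equiv), THF/MeOH, −40 °C
Reagents that add atoms: none
Why: Chemoselective borohydride reduction, as the strained cyclobutanone is far more electrophilic than the vinylogous-ester-like chromanone; hydride should arrive on the convex face and the carbinol configuration is erased in step 14.

**Step 13**
Reactants: 19 4-bromocatechol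
Product: 20 4-bromo-1,2-bis(tert-butyldimethylsilyloxy)benzene
Conditions: TBSCl (2.4 equiv), imidazole, DMF, rt
Reagents that add atoms: tert-butyldimethylsilyl chloride, CC(C)(C)[Si](C)(C)Cl
Why: Imidazole-mediated silylation protects both phenols as fluoride-labile ethers that can be removed at the end without the acid that a chromene would not tolerate.

**Step 14**
Reactants: 18 Cd cyclobutanol of 17; 20 4-bromo-1,2-bis(tert-butyldimethylsilyloxy)benzene
Product: 22 bis-TBS aryl chromanone (Cb S; Cc R; Cd S; the 3,4-bis(TBSO)phenyl group on the convex face of ring D and trans to the C5–Cc bond), via benzoxazoline adduct 21 (not isolated)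
Conditions: 5,7-di-tert-butyl-3-phenylbenzoxazolium BF4 (1.2 equiv), pyridine, MTBE, rt; then 20, Ir(ppy)2(dtbbpy)PF6 (1 mol%), NiBr2·dtbbpy (5 mol%), quinuclidine, DMA, blue LEDs, rt
Reagents that add atoms: none
Why: Nickel/photoredox deoxygenative arylation, in which oxidation and β-scission of the alcohol–benzoxazolium adduct release the secondary cyclobutyl radical at Cd and the aryl–nickel species captures it and reductively eliminates on the convex face, anti to the arene on Cc, so Cd is set with ring E trans to ring A whichever alcohol epimer is used.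

**Step 15**
Reactants: 22 bis-TBS aryl chromanone
Product: 23 bis-TBS aryl chroman-4-ol (C4 epimers)
Conditions: LiBH4, THF, 0 °C→rt
Reagents that add atoms: none
Why: Hydride reduction of the aryl ketone in an aprotic medium leaves the aryl silyl ethers intact, and the carbinol configuration is irrelevant.

**Step 16**
Reactants: 23 bis-TBS aryl chroman-4-ol
Product: 24 bis-TBS ether of the target (2,2-dimethyl-2H-chromene)
Conditions: p-TsOH·H2O (5 mol%), toluene, 50 °C
Reagents that add atoms: none
Why: Acid-catalysed E1 dehydration of the benzylic alcohol, whose cation is stabilised by the ortho ring oxygen and the para methoxy group, gives the conjugated 2H-chromene.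

**Step 17**
Reactants: 24 bis-TBS ether of the target
Product: 25 CNP0207533.1 (target)
Conditions: TBAF (2.4 equiv), AcOH (2.4 equiv), THF, 0 °C, under Ar
Reagents that add atoms: none
Why: Fluoride desilylation of the aryl silyl ethers, buffered with acetic acid under argon so that the liberated catechol is not oxidised and the chromene sees no strong acid.

**Compound list**
1 | phloroglucinol | Oc1cc(O)cc(O)c1 | starting material
2 | 3-methylbut-2-enoic acid | CC(C)=CC(=O)O | starting material
3 | 3-methyl-1-(2,4,6-trihydroxyphenyl)but-2-en-1-one (formed in situ) | CC(C)=CC(=O)c1c(O)cc(O)cc1O | intermediate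
4 | 5,7-dihydroxy-2,2-dimethylchroman-4-one | Oc1cc2c(c(O)c1)C(=O)CC(C)(C)O2 | intermediate
5 | 5-hydroxy-7-methoxy-2,2-dimethylchroman-4-one | COc1cc2c(c(O)c1)C(=O)CC(C)(C)O2 | intermediate
6 | 5-hydroxy-6-iodo-7-methoxy-2,2-dimethylchroman-4-one | COc1cc2c(c(O)c1I)C(=O)CC(C)(C)O2 | intermediate
7 | 6-iodo-7-methoxy-2,2-dimethyl-4-oxochroman-5-yl acetate | COc1cc2c(c(OC(C)=O)c1I)C(=O)CC(C)(C)O2 | intermediate
8 | (1R,3R)-cis-pinonic acid | OC(=O)C[C@H]1C[C@@H](C(C)=O)C1(C)C | starting material
9 | 2-[(1R,3R)-3-acetoxy-2,2-dimethylcyclobutyl]acetic acid | OC(=O)C[C@H]1C[C@@H](OC(C)=O)C1(C)C | intermediate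
10 | acyl hypoiodite of 9 (formed in situ) | IOC(=O)C[C@H]1C[C@@H](OC(C)=O)C1(C)C | intermediate
11 | (1R,3S)-3-(iodomethyl)-2,2-dimethylcyclobutyl acetate | IC[C@H]1C[C@@H](OC(C)=O)C1(C)C | intermediate
12 | {[(1S,3R)-3-acetoxy-2,2-dimethylcyclobutyl]methyl}zinc iodide (formed in situ) | I[Zn]C[C@H]1C[C@@H](OC(C)=O)C1(C)C | intermediate
13 | 6-{[(1S,3R)-3-acetoxy-2,2-dimethylcyclobutyl]methyl}-7-methoxy-2,2-dimethyl-4-oxochroman-5-yl acetate | COc1cc2c(c(OC(C)=O)c1C[C@H]1C[C@@H](OC(C)=O)C1(C)C)C(=O)CC(C)(C)O2 | intermediate
14 | 5-hydroxy-6-{[(1S,3R)-3-hydroxy-2,2-dimethylcyclobutyl]methyl}-7-methoxy-2,2-dimethylchroman-4-one | COc1cc2c(c(O)c1C[C@H]1C[C@@H](O)C1(C)C)C(=O)CC(C)(C)O2 | intermediate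
15 | 6-{[(1S,3R)-3-hydroxy-2,2-dimethylcyclobutyl]methyl}-7-methoxy-2,2-dimethyl-4-oxochroman-5-yl trifluoromethanesulfonate | COc1cc2c(c(OS(=O)(=O)C(F)(F)F)c1C[C@H]1C[C@@H](O)C1(C)C)C(=O)CC(C)(C)O2 | intermediate
16 | 6-{[(1S)-2,2-dimethyl-3-oxocyclobutyl]methyl}-7-methoxy-2,2-dimethyl-4-oxochroman-5-yl trifluoromethanesulfonate (key-step precursor) | COc1cc2c(c(OS(=O)(=O)C(F)(F)F)c1C[C@H]1CC(=O)C1(C)C)C(=O)CC(C)(C)O2 | intermediate
17 | cis-fused cyclobuta-indano-chromanone diketone (Cb S, Cc S; C=O at Cd and C4; key-step product) | COc1cc2c(c3c1C[C@H]1[C@@H]3C(=O)C1(C)C)C(=O)CC(C)(C)O2 | intermediate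
18 | Cd alcohol of 17 (endo epimer drawn: OH cis to the C5–Cc bond; chromanone intact) | COc1cc2c(c3c1C[C@H]1[C@@H]3[C@@H](O)C1(C)C)C(=O)CC(C)(C)O2 | intermediate
19 | 4-bromocatechol | Oc1ccc(Br)cc1O | starting material
20 | 4-bromo-1,2-bis(tert-butyldimethylsilyloxy)benzene | CC(C)(C)[Si](C)(C)Oc1ccc(Br)cc1O[Si](C)(C)C(C)(C)C | intermediate
21 | 2-alkoxy-5,7-di-tert-butyl-3-phenyl-2,3-dihydrobenzoxazole adduct of 18 (formed in situ; acetal carbon unassigned) | COc1cc2c(c3c1C[C@H]1[C@@H]3[C@@H](OC4Oc5c(cc(cc5C(C)(C)C)C(C)(C)C)N4c4ccccc4)C1(C)C)C(=O)CC(C)(C)O2 | intermediate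
22 | Cd-[3,4-bis(tert-butyldimethylsilyloxy)phenyl] tetracyclic chromanone (Cb S, Cc R, Cd S; aryl trans to the C5–Cc bond) | COc1cc2c(c3c1C[C@H]1[C@@H]3[C@H](c3ccc(O[Si](C)(C)C(C)(C)C)c(O[Si](C)(C)C(C)(C)C)c3)C1(C)C)C(=O)CC(C)(C)O2 | intermediate
23 | chroman-4-ol of 22 (C4 epimers) | COc1cc2c(c3c1C[C@H]1[C@@H]3[C@H](c3ccc(O[Si](C)(C)C(C)(C)C)c(O[Si](C)(C)C(C)(C)C)c3)C1(C)C)C(O)CC(C)(C)O2 | intermediate
24 | bis-TBS ether of the target (2,2-dimethyl-2H-chromene) | COc1cc2c(c3c1C[C@H]1[C@@H]3[C@H](c3ccc(O[Si](C)(C)C(C)(C)C)c(O[Si](C)(C)C(C)(C)C)c3)C1(C)C)C=CC(C)(C)O2 | intermediate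
25 | CNP0207533.1 (Cb S, Cc R, Cd S) | COc1cc2c(c3c1C[C@H]1[C@@H]3[C@H](c3ccc(O)c(O)c3)C1(C)C)C=CC(C)(C)O2 | target

**Totals**
Total steps: 17. Longest linear sequence: 14 (steps 1–4, 7–12, 14–17).

**Steps most likely to fail**

1. Step 11. Enolisation of the hindered cyclobutanone by the weak base may be slow, so that the aryl–palladium triflate is reduced or the triflate is hydrolysed before C–C bond formation. Any nucleophile present could also open the strained ketone. Fallback, from 16 back to 17: both ketones of 16 are silylated with TMSOTf/Et3N to the bis(trimethylsilyl enol ether) F1. Pd(dba)2/P(t-Bu)3 with CsF (catalytic ZnF2) in DMF then couples the cyclobutenyl silyl ether with the triflate through a fluoride-released enolate, without a Brønsted base. The chromenyl silyl ether cannot reach C5 and is hydrolysed on work-up, which gives 17.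

2. Step 14. Capture of the neopentyl-type cyclobutyl radical by the aryl–nickel species may be slower than hydrogen abstraction or loss of the radical, and delivery of the electron-rich aryl group may not be fully face-selective. Fallback, from 18 back to 22: 18 is acylated with oxalyl chloride and hydrolysed to the alkyl hydrogen oxalate F2, an isolable radical precursor. With Ir[dF(CF3)ppy]2(dtbbpy)PF6, NiBr2·dtbbpy and CsHCO3 in dioxane/DMSO under blue light at 70 °C, oxidation and double decarboxylation give the same Cd radical for nickel coupling with 20.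

3. Step 7. Transmetalation and reductive elimination at the di-ortho-substituted aryl–palladium centre may lag behind protodemetalation and homocoupling. Fallback, from 9 back to 13: 9 is converted with N-hydroxyphthalimide, DIC and DMAP into the redox-active ester F3. Nickel-catalysed decarboxylative reductive arylation with 7 (NiBr2·glyme, dtbbpy, Zn, DMA) then gives 13. A high nickel loading is used so that radical capture competes with ring opening of the cyclobutylmethyl radical.

**Further compounds**
F1 | step 11 | bis(trimethylsilyl enol ether) of 16 (cyclobutenyl and 2H-chromen-4-yl silyl ethers) | COc1cc2c(c(OS(=O)(=O)C(F)(F)F)c1C[C@H]1C=C(O[Si](C)(C)C)C1(C)C)C(O[Si](C)(C)C)=CC(C)(C)O2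
F2 | step 14 | alkyl hydrogen oxalate of 18 | COc1cc2c(c3c1C[C@H]1[C@@H]3[C@@H](OC(=O)C(=O)O)C1(C)C)C(=O)CC(C)(C)O2
F3 | step 7 | N-hydroxyphthalimide ester of 9 | O=C(C[C@H]1C[C@@H](OC(C)=O)C1(C)C)ON1C(=O)c2ccccc2C1=O
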